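## Analysis of the target

The target is a p-terphenyl whose central benzene ring (ring B, C1' to C6') carries 4-hydroxyphenyl rings (rings A and C) at C1' and C4', free hydroxyl groups at C2' and C3', and benzoyloxy groups at C5' and C6'. Ring B is hexasubstituted, with four oxygens arranged as two ortho pairs that are separated by the two aryl-bearing carbons. There is no stereocenter; rings A and C are para-substituted and symmetric about the biaryl axes, so no atropisomers arise, and a twofold axis runs through the midpoints of C2'-C3' and C5'-C6'. The sensitive groups are the two aryl benzoates, which are cleaved or transesterified by base and nucleophiles, and the electron-rich 2',3'-catechol, which air-oxidizes to an ortho-quinone, fastest in base. The carbon skeleton amounts to only two biaryl bonds, so the difficulty lies in telling the two ortho oxygen pairs apart on a crowded ring, one pair acylated and the other free, while the outer phenols also end up free. The plan rests on one feature: in a 3,6-diarylcatechol, C2' and C3' are the only ring B carbons that still carry hydrogen, and in the corresponding ortho-quinone they are the β-carbons of the enones C6'(=O)-C1'=C2' and C5'(=O)-C4'=C3'. An oxygen nucleophile can therefore be placed exactly there, and the product holds the two oxygen pairs in different oxidation states (carbonyl and ether).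

## Retrosynthetic reasoning

**17 to 16.** The four benzylic C-O bonds of 16 are cut last. All four phenols that are free in 17 (C4, C4'', C2', C3') carry the same protecting group, so one neutral hydrogenolysis should release them together and leave the aryl benzoates alone. In 17 each free ring B hydroxyl is separated from the nearest ester by an aryl-bearing carbon, so an intramolecular acyl shift is not possible.

**16 to 13 and 14.** The two acyl-oxygen bonds are cut, which leads to the catechol oxidation level and two molecules of benzoyl chloride 14. The free catechol 12 is too electron-rich to store or to carry through a solvent change, so the acylation is run on its zinc salt 15, which is made by metal reduction of quinone 13 in the same flask. In 13 the oxygens at C5' and C6' are carbonyls and those at C2' and C3' are ethers; this difference sends the benzoyl groups to the correct pair.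

**13 to 8 and 9.** The C2'-O and C3'-O bonds are cut, returning 13 to quinone 8 and two molecules of benzyl alcohol 9. Quinone 8 has hydrogen only at these two carbons and both are enone β-positions. The forward reaction is two conjugate additions of 9, each followed by tautomerization (to 10, then 12) and reoxidation (to 11, then 13). Cutting here and not at the biaryl bonds means the skeleton is complete before the delicate oxygenation, and the symmetry lets both C-O bonds form in one operation. The forward step has to drive the second addition, keep water out and stop at 13.

**8 to 7 to 6.** Quinone 8 is the two-electron oxidation product of catechol 7, and 7 is released from its bis(methoxymethyl) ether 6 by acid. The acetal is chosen because its removal spares the benzyl ethers on rings A and C, and because it directs the metalation earlier in the route.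

**6 to 4 and 5.** Both biaryl bonds (C1'-C1 and C4'-C1'') are cut at once, giving dibromide 4 and two molecules of boronic acid 5. The symmetry allows a single double cross-coupling. The benzyl ethers arrive with 5, after all organolithium chemistry is finished, which matters because the benzylic CH2 of an aryl benzyl ether is attacked by such strong bases.

**4 to 2 to 1.** The two C-Br bonds are traced to C-H bonds of 2 through the dilithio arene 3. Electrophilic bromination of a catechol diether would go para to oxygen (C4 and C5), the wrong carbons. The acetal oxygens direct metalation to the ortho carbons C3 and C6, which are the ones needed. Ether 2 comes from catechol 1 by double acetalization.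

## Alternatives that were turned down

**Alternative 1:** Ring B is cut into three two-carbon pieces. RhCl(PPh3)3 (monovalent rhodium) would join the silicon-tethered bis(ynol ether) A1 with di-tert-butoxyethyne A2 in a [2+2+2] cycloaddition, forming C5'-C6', C1'-C2' and C3'-C4' and giving benzodioxasilole A3.
- For: it is convergent, and the tether fixes the aryl groups para to each other. The four ring B oxygens arrive already sorted into a silylene-bridged pair and a tert-butyl pair. On convergence and built-in differentiation it is stronger than the chosen route.
- Against: A1 is a bis(siloxyalkyne), hydrolytically fragile and prone to ketene-type decomposition. A2 is thermally labile, losing its tert-butyl groups by elimination on mild heating, while this catalyst usually needs heat. All three alkynes are electron-rich, so metallacycle formation and insertion are electronically mismatched, and A3 has tert-butoxy groups next to aryl groups on a hexasubstituted ring.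
- Step economy: after A3 come desilylation, benzoylation, acid cleavage of the tert-butyl ethers and hydrogenolysis, on top of making A1 and A2. The count is not below that of the chosen route.
- Comparison: the chosen route starts from an intact benzene ring and makes its C-C bonds by a routine cross-coupling. In place of differentiation by construction it offers differentiation by oxidation state in 13.

**Alternative 2:** The C5'-O and C6'-O ester bonds are traced back to C-C(=O) bonds. CF3CO3H buffered with Na2HPO4 would oxidize diketone A4 twice, with migration of ring B, to dibenzoate A5 (the same compound as 16).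
- For: the benzoates are installed directly, no catechol or quinone is handled, and A5 is one hydrogenolysis from the target. Ring B carries an alkoxy group para to each ketone and should migrate in preference to phenyl. On directness of ester installation it is stronger than the chosen route.
- Against: each carbonyl of A4 is flanked by an aryl group and a benzoyl group, so it is twisted and shielded, and addition of the peracid to the carbonyl should be slow. The peracid is a strong electrophilic oxidant, and A4 contains six electron-rich alkoxyarene units open to ring oxidation and benzyl ether damage.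
- Step economy: A4 is itself a hexasubstituted benzene with two adjacent aroyl groups, whose assembly is a synthesis of its own that must still solve the C2'/C3' oxygenation.
- Comparison: the chosen route reaches the same compound 16 by way of quinone 13, whose formation needs only the mild oxidant Ag2O, which leaves benzyl ethers alone.

**Alternative 3:** Ring B is made by ring expansion of a squarate-derived cyclobutenone. Heating cyclobutenone A6 in toluene would open the four-membered ring to dienylketene A7, whose 6π electrocyclization forms C2'-C3' and gives, after tautomerization, phenol A8.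
- For: the regiochemistry is fixed by the order in which the substituents are attached to the four-membered ring, the key step is neutral and thermal, and crowded phenols are a known strength of this chemistry. On certainty of regiochemistry it is stronger than the chosen route.
- Against: A8 carries four different oxygen functions where the target needs two kinds. The assembly of A6 needs two different carbon nucleophiles added in sequence to a four-membered-ring precursor, one of them a β-alkoxyvinyl metal species that can lose alkoxide by β-elimination, and then protection of a tertiary alkoxide. The tert-butyl vinylogous ester of A6 may also suffer thermal elimination at the thermolysis temperature.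
- Step economy: A8 still needs benzylation, acid cleavage of two groups, benzoylation and hydrogenolysis. The route is clearly longer and ignores the twofold symmetry.
- Comparison: the chosen route uses the symmetry twice, in one double cross-coupling and one double oxygenation.

Key step: step 6

Remark on the chemistry: rotation about both biaryl axes is taken as free, so the target and all intermediates are treated as single achiral compounds. The zinc catecholate 15 is drawn as a monomeric chelate, although in THF it is expected to be solvated and aggregated.

## Route

Step 1
Reactants: 1 catechol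
Product: 2 1,2-bis(methoxymethoxy)benzene
Conditions: NaH, DMF, 0 °C; then MOMCl, 0 °C → rt
Reagents that add atoms: chloromethyl methyl ether, COCCl
Why: Williamson-type O-alkylation of the catechol dianion by the reactive α-chloro ether; both phenols should react and the acetal is stable to the strong bases used next.

Step 2
Reactants: 2 1,2-bis(methoxymethoxy)benzene
Product: 4 1,4-dibromo-2,3-bis(methoxymethoxy)benzene, via 3,6-dilithio arene 3 (not isolated)
Conditions: n-BuLi, TMEDA, Et2O, 0 °C → rt; then BrCl2C-CCl2Br, −78 °C → rt
Reagents that add atoms: 1,2-dibromo-1,1,2,2-tetrachloroethane, ClC(Cl)(Br)C(Cl)(Cl)Br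
Why: Double directed ortho-metalation, in which each acetal oxygen directs deprotonation to its free ortho carbon (C3 and C6), as known for catechol diethers. The dilithio arene 3 is then brominated by halogen transfer from the polyhaloethane, which collapses to tetrachloroethene and offers no acidic proton.

Step 3
Reactants: 4 1,4-dibromo-2,3-bis(methoxymethoxy)benzene; 5 4-(benzyloxy)phenylboronic acid
Product: 6 4,4''-bis(benzyloxy)-2',3'-bis(methoxymethoxy)-1,1':4',1''-terphenyl
Conditions: Pd(OAc)2, SPhos, K3PO4, toluene/H2O, 90 °C
Reagents that add atoms: 4-(benzyloxy)phenylboronic acid (second equivalent of 5), OB(O)c1ccc(OCc2ccccc2)cc1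
Why: Double Suzuki-Miyaura coupling, one molecule of 5 for each C-Br bond: oxidative addition of zerovalent palladium, transmetalation from the boronate and reductive elimination. Each bromide has only one ortho substituent, and a bulky electron-rich biarylphosphine suits electron-rich aryl bromides.

Step 4
Reactants: 6 4,4''-bis(benzyloxy)-2',3'-bis(methoxymethoxy)-1,1':4',1''-terphenyl
Product: 7 3,6-bis(4-benzyloxyphenyl)benzene-1,2-diol
Conditions: HCl (aq., cat.), MeOH/THF, 50 °C, Ar
Reagents that add atoms: none
Why: Acid-catalysed acetal exchange transfers the formaldehyde unit to methanol and frees both phenols; aryl benzyl ethers are stable to dilute acid, and argon protects the catechol from air oxidation.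

Step 5
Reactants: 7 3,6-bis(4-benzyloxyphenyl)benzene-1,2-diol
Product: 8 3,6-bis(4-benzyloxyphenyl)-1,2-benzoquinone
Conditions: Ag2O, Na2SO4, CH2Cl2, rt, dark
Reagents that add atoms: none
Why: Two-electron oxidation of a catechol to the ortho-quinone by Ag2O under neutral conditions, with the drying agent taking up the water formed. The aryl groups at C3 and C6 should suppress the Diels-Alder dimerization typical of unhindered ortho-quinones.

Step 6
Reactants: 8 3,6-bis(4-benzyloxyphenyl)-1,2-benzoquinone; 9 benzyl alcohol
Product: 13 4,5-bis(benzyloxy)-3,6-bis(4-benzyloxyphenyl)-1,2-benzoquinone, via 4-benzyloxy catechol 10 (not isolated), via 4-benzyloxy quinone 11 (not isolated), via 4,5-bis(benzyloxy) catechol 12 (not isolated)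
Conditions: BnOH (excess), Cs2CO3 (substoichiometric), Ag2O, 4 Å MS, THF, 0 °C → rt, Ar, dark
Reagents that add atoms: benzyl alcohol (second equivalent of 9), OCc1ccccc1
Why: Benzyl alkoxide, present in low concentration through Cs2CO3, adds in 1,4-fashion to C4 of quinone 8 (β to the C2 carbonyl), and the adduct enolizes to the aromatic catechol 10. Ag2O, which does not attack benzyl ethers or benzyl alcohol at room temperature, oxidizes 10 to quinone 11; there the new alkoxy group donates only into the C2 carbonyl, so C5 remains the β-carbon of an unperturbed enone. A second molecule of benzyl alcohol adds at C5 to give catechol 12, and oxidation gives 13. The closest known reaction type is the oxidative alkoxylation of ortho-benzoquinone and of 3,6-dialkyl ortho-benzoquinones by alcohols and alkoxides to 4-alkoxy and 4,5-dialkoxy quinones. No ring is closed and no stereocenter is formed. The selectivity needed is conjugate addition at C4 and C5 in preference to attack at C3, C6 or the carbonyls: addition at the aryl-bearing carbons or at C=O gives adducts that cannot aromatize and revert, while the C4 and C5 adducts are drained by tautomerization and oxidation. The sequence should stop at 13 because no ring hydrogen remains and both enones have become vinylogous esters. The sieves and the large excess of alcohol keep the water released in each oxidation from competing as a nucleophile.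

Step 7
Reactants: 13 4,5-bis(benzyloxy)-3,6-bis(4-benzyloxyphenyl)-1,2-benzoquinone; 14 benzoyl chloride
Product: 16 4,5-bis(benzyloxy)-3,6-bis(4-benzyloxyphenyl)-1,2-phenylene dibenzoate, via zinc catecholate 15 (not isolated)
Conditions: Zn dust, THF, rt, Ar; then Et3N, DMAP (cat.), BzCl, 0 °C → rt
Reagents that add atoms: benzoyl chloride (second equivalent of 14), O=C(Cl)c1ccccc1
Why: Reductive acylation of a quinone: two-electron transfer from zinc metal to the ortho-quinone gives the zinc catecholate 15, as known for 3,6-disubstituted ortho-quinones, and DMAP-catalysed O-acylation then esterifies exactly the two oxygens that were carbonyls. The free catechol is never exposed to air or to a solvent change, the amine binds the ZnCl2 formed so that it does not activate the acyl chloride toward the ethers, and the four benzyl ethers are otherwise inert.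

Step 8
Reactants: 16 4,5-bis(benzyloxy)-3,6-bis(4-benzyloxyphenyl)-1,2-phenylene dibenzoate
Product: 17 4,5-dihydroxy-3,6-bis(4-hydroxyphenyl)-1,2-phenylene dibenzoate (the target)
Conditions: H2 (1 atm), Pd/C, EtOAc/THF, rt
Reagents that add atoms: none
Why: Hydrogenolysis of the four benzylic C-O bonds over Pd/C; aryl benzoates have no benzylic C-O bond and should survive in a neutral, non-nucleophilic solvent. The freed hydroxyls at C2' and C3' are not ortho to the esters, so no acyl migration is expected.

## Compound list

1 | catechol | Oc1ccccc1O | starting material
2 | 1,2-bis(methoxymethoxy)benzene | COCOc1ccccc1OCOC | intermediate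
3 | 3,6-dilithio-1,2-bis(methoxymethoxy)benzene | [Li]c1ccc([Li])c(OCOC)c1OCOC | intermediate
4 | 1,4-dibromo-2,3-bis(methoxymethoxy)benzene | COCOc1c(Br)ccc(Br)c1OCOC | intermediate
5 | 4-(benzyloxy)phenylboronic acid | OB(O)c1ccc(OCc2ccccc2)cc1 | starting material
6 | 4,4''-bis(benzyloxy)-2',3'-bis(methoxymethoxy)-1,1':4',1''-terphenyl | COCOc1c(-c2ccc(OCc3ccccc3)cc2)ccc(-c2ccc(OCc3ccccc3)cc2)c1OCOC | intermediate
7 | 3,6-bis(4-benzyloxyphenyl)benzene-1,2-diol | Oc1c(-c2ccc(OCc3ccccc3)cc2)ccc(-c2ccc(OCc3ccccc3)cc2)c1O | intermediate
8 | 3,6-bis(4-benzyloxyphenyl)-1,2-benzoquinone | O=C1C(=O)C(c2ccc(OCc3ccccc3)cc2)=CC=C1c1ccc(OCc2ccccc2)cc1 | intermediate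
9 | benzyl alcohol | OCc1ccccc1 | starting material
10 | 4-(benzyloxy)-3,6-bis(4-benzyloxyphenyl)benzene-1,2-diol | Oc1c(O)c(-c2ccc(OCc3ccccc3)cc2)c(OCc2ccccc2)cc1-c1ccc(OCc2ccccc2)cc1 | intermediate
11 | 4-(benzyloxy)-3,6-bis(4-benzyloxyphenyl)-1,2-benzoquinone | O=C1C(=O)C(c2ccc(OCc3ccccc3)cc2)=C(OCc2ccccc2)C=C1c1ccc(OCc2ccccc2)cc1 | intermediate
12 | 4,5-bis(benzyloxy)-3,6-bis(4-benzyloxyphenyl)benzene-1,2-diol | Oc1c(O)c(-c2ccc(OCc3ccccc3)cc2)c(OCc2ccccc2)c(OCc2ccccc2)c1-c1ccc(OCc2ccccc2)cc1 | intermediate
13 | 4,5-bis(benzyloxy)-3,6-bis(4-benzyloxyphenyl)-1,2-benzoquinone | O=C1C(=O)C(c2ccc(OCc3ccccc3)cc2)=C(OCc2ccccc2)C(OCc2ccccc2)=C1c1ccc(OCc2ccccc2)cc1 | intermediate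
14 | benzoyl chloride | O=C(Cl)c1ccccc1 | starting material
15 | zinc 4,5-bis(benzyloxy)-3,6-bis(4-benzyloxyphenyl)benzene-1,2-diolate (zinc catecholate, drawn as the monomeric chelate) | [Zn]1Oc2c(O1)c(-c1ccc(OCc3ccccc3)cc1)c(OCc1ccccc1)c(OCc1ccccc1)c2-c1ccc(OCc2ccccc2)cc1 | intermediate
16 | 4,5-bis(benzyloxy)-3,6-bis(4-benzyloxyphenyl)-1,2-phenylene dibenzoate | O=C(Oc1c(OC(=O)c2ccccc2)c(-c2ccc(OCc3ccccc3)cc2)c(OCc2ccccc2)c(OCc2ccccc2)c1-c1ccc(OCc2ccccc2)cc1)c1ccccc1 | intermediate
17 | 4,5-dihydroxy-3,6-bis(4-hydroxyphenyl)-1,2-phenylene dibenzoate | O=C(Oc1c(OC(=O)c2ccccc2)c(-c2ccc(O)cc2)c(O)c(O)c1-c1ccc(O)cc1)c1ccccc1 | target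

## Step count and least certain steps

Total step count: 8. Longest linear sequence: 8 steps, from catechol 1 to target 17.

**Step 6 (key step).** The most likely failure is that the sequence stalls after the first addition. In quinone 11, C5 lies between an aryl group and the new benzyloxy group, and the ring is less electrophilic than in 8. Two side processes can add to this: water released by each oxidation can compete as a nucleophile, and alkoxide-to-quinone hydride transfer can cycle material between 8 and 7 without progress. The fallback oxygenates before it arylates. Catechol 1 is oxidized by Ag2O in the presence of excess benzyl alcohol 9, on the unhindered parent system as in the classical methanol case, to give 4,5-bis(benzyloxy)-1,2-benzoquinone F1. Reduction with Na2S2O4 gives 4,5-bis(benzyloxy)benzene-1,2-diol F2, and NaH with chloromethyl methyl ether gives 1,2-bis(benzyloxy)-4,5-bis(methoxymethoxy)benzene F3. Electrophilic bromination with N-bromosuccinimide in MeCN can only occur at the two remaining ring positions and gives 1,2-bis(benzyloxy)-3,6-dibromo-4,5-bis(methoxymethoxy)benzene F4. Double Suzuki coupling with boronic acid 5 (Pd(OAc)2, SPhos, K3PO4) gives 1,2-bis(benzyloxy)-3,6-bis(4-benzyloxyphenyl)-4,5-bis(methoxymethoxy)benzene F5, and HCl in MeOH/THF under argon releases catechol 12. This is benzoylated at once with benzoyl chloride 14 (Et3N, DMAP, CH2Cl2), and the route is rejoined at 16.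

**Step 2.** The second metalation may be incomplete. During the quench, lithium-bromine exchange between unreacted aryllithium and newly formed aryl bromide may also scramble the halogen and give mixtures. The fallback sets out from 2 and uses two single metalations with silicon as a placeholder, since silicon does not exchange with alkyllithiums. n-BuLi then chlorotrimethylsilane gives [2,3-bis(methoxymethoxy)phenyl]trimethylsilane F6. A second round with n-BuLi/TMEDA and chlorotrimethylsilane gives [2,3-bis(methoxymethoxy)-1,4-phenylene]bis(trimethylsilane) F7. Ipso-iododesilylation with ICl (CH2Cl2, NaHCO3, −78 °C) gives 1,4-diiodo-2,3-bis(methoxymethoxy)benzene F8, which replaces 4 in the coupling of step 3 and returns to the route at 6.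

**Step 7.** The heterogeneous electron transfer may stop short of the catecholate stage. The aggregated zinc catecholate may also be acylated only once, because the second oxygen is flanked by an aryl group and the first benzoate. In addition, zinc salts together with the acyl chloride may begin to cleave benzyl ethers if the amine does not hold them. The fallback sets out from 13 and separates the metal from the acylation. Reductive silylation (Zn, chlorotrimethylsilane, THF), in which the small silyl chloride also activates the metal surface, gives [4,5-bis(benzyloxy)-3,6-bis(4-benzyloxyphenyl)-1,2-phenylene]bis(oxy)bis(trimethylsilane) F9, which is freed from zinc salts by aqueous work-up. Fluoride-triggered acylation (benzoyl chloride 14, CsF, MeCN) then unmasks each phenoxide as a free, more nucleophilic anion in the presence of the acylating agent and returns to the route at 16.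

**Step 8.** Cleavage of the two ring B benzyl ethers, each crowded by an aryl group and a neighbouring ether, may lag behind the outer ones and give partly debenzylated mixtures. Long exposure also raises the risk of air oxidation of the product catechol during filtration. The fallback sets out from 16 and replaces hydrogenolysis by Lewis-acid debenzylation with BCl3 and pentamethylbenzene as cation scavenger (CH2Cl2, −78 °C), which spares aryl esters and gives 17 directly. No new intermediate is formed.

## Further compounds

F1 | step 6 | 4,5-bis(benzyloxy)-1,2-benzoquinone | O=C1C=C(OCc2ccccc2)C(OCc2ccccc2)=CC1=O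
F2 | step 6 | 4,5-bis(benzyloxy)benzene-1,2-diol | Oc1cc(OCc2ccccc2)c(OCc2ccccc2)cc1O
F3 | step 6 | 1,2-bis(benzyloxy)-4,5-bis(methoxymethoxy)benzene | COCOc1cc(OCc2ccccc2)c(OCc2ccccc2)cc1OCOC
F4 | step 6 | 1,2-bis(benzyloxy)-3,6-dibromo-4,5-bis(methoxymethoxy)benzene | COCOc1c(Br)c(OCc2ccccc2)c(OCc2ccccc2)c(Br)c1OCOC
F5 | step 6 | 1,2-bis(benzyloxy)-3,6-bis(4-benzyloxyphenyl)-4,5-bis(methoxymethoxy)benzene | COCOc1c(-c2ccc(OCc3ccccc3)cc2)c(OCc2ccccc2)c(OCc2ccccc2)c(-c2ccc(OCc3ccccc3)cc2)c1OCOC
F6 | step 2 | [2,3-bis(methoxymethoxy)phenyl]trimethylsilane | COCOc1cccc([Si](C)(C)C)c1OCOC
F7 | step 2 | [2,3-bis(methoxymethoxy)-1,4-phenylene]bis(trimethylsilane) | COCOc1c([Si](C)(C)C)ccc([Si](C)(C)C)c1OCOC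
F8 | step 2 | 1,4-diiodo-2,3-bis(methoxymethoxy)benzene | COCOc1c(I)ccc(I)c1OCOC
F9 | step 7 | [4,5-bis(benzyloxy)-3,6-bis(4-benzyloxyphenyl)-1,2-phenylene]bis(oxy)bis(trimethylsilane) | C[Si](C)(C)Oc1c(O[Si](C)(C)C)c(-c2ccc(OCc3ccccc3)cc2)c(OCc2ccccc2)c(OCc2ccccc2)c1-c1ccc(OCc2ccccc2)cc1
F0 | step 8 | none | none
A1 | alternative 1 | di-tert-butylbis[(4-benzyloxyphenyl)ethynyloxy]silane | CC(C)(C)[Si](OC#Cc1ccc(OCc2ccccc2)cc1)(OC#Cc1ccc(OCc2ccccc2)cc1)C(C)(C)C
A2 | alternative 1 | di-tert-butoxyethyne | CC(C)(C)OC#COC(C)(C)C
A3 | alternative 1 | 4,7-bis(4-benzyloxyphenyl)-5,6-di-tert-butoxy-2,2-di-tert-butyl-1,3,2-benzodioxasilole | CC(C)(C)[Si]1(C(C)(C)C)Oc2c(O1)c(-c1ccc(OCc3ccccc3)cc1)c(OC(C)(C)C)c(OC(C)(C)C)c2-c1ccc(OCc2ccccc2)cc1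
A4 | alternative 2 | 1,2-dibenzoyl-4,5-bis(benzyloxy)-3,6-bis(4-benzyloxyphenyl)benzene | O=C(c1ccccc1)c1c(C(=O)c2ccccc2)c(-c2ccc(OCc3ccccc3)cc2)c(OCc2ccccc2)c(OCc2ccccc2)c1-c1ccc(OCc2ccccc2)cc1
A5 | alternative 2 | 4,5-bis(benzyloxy)-3,6-bis(4-benzyloxyphenyl)-1,2-phenylene dibenzoate | O=C(Oc1c(OC(=O)c2ccccc2)c(-c2ccc(OCc3ccccc3)cc2)c(OCc2ccccc2)c(OCc2ccccc2)c1-c1ccc(OCc2ccccc2)cc1)c1ccccc1
A6 | alternative 3 | 4-[2-(benzyloxy)-1-(4-benzyloxyphenyl)ethenyl]-2-(4-benzyloxyphenyl)-3-tert-butoxy-4-(methoxymethoxy)cyclobut-2-en-1-one (racemic, alkene geometry open) | O=C1C(c2ccc(OCc3ccccc3)cc2)=C(OC(C)(C)C)C1(OCOC)C(=COCc1ccccc1)c1ccc(OCc2ccccc2)cc1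
A7 | alternative 3 | 6-(benzyloxy)-2,5-bis(4-benzyloxyphenyl)-3-tert-butoxy-4-(methoxymethoxy)hexa-1,3,5-trien-1-one (dienylketene, alkene geometries open) | O=C=C(c1ccc(OCc2ccccc2)cc1)C(OC(C)(C)C)=C(OCOC)C(=COCc1ccccc1)c1ccc(OCc2ccccc2)cc1
A8 | alternative 3 | 2-(benzyloxy)-3,6-bis(4-benzyloxyphenyl)-5-tert-butoxy-4-(methoxymethoxy)phenol | Oc1c(-c2ccc(OCc3ccccc3)cc2)c(OC(C)(C)C)c(OCOC)c(-c2ccc(OCc3ccccc3)cc2)c1OCc1ccccc1
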